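(The readings are calculated for substances that don't exist.)

Percent of the starting material charged is the unit of both products, and dividing it by a nucleophile's equivalents gives the fraction of that nucleophile spent. The new flask lies between the ochre and blue runs in protic impurity.

| flask | starting material | first nucleophile | second nucleophile | capture agent | protic impurity | remark | time |
|---|---|---|---|---|---|---|---|
| ochre | 2 mM | 1.2 equiv | 1.05 equiv | 0.60 mM | 0.20 mM | run made earlier |  |
| blue | 2 mM | 1.2 equiv | 1.05 equiv | 0.60 mM | 0.80 mM | run made earlier |  |
| flask | 2.0 mM | 1.20 equiv | 1.05 equiv | 0.600 mM | 0.400 mM |  | 30 min |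

| run | time / min | other capture product / % | target / % |
|---|---|---|---|
| ochre | 2.50 | 37.7 | 37.3 |
| ochre | 5.00 | 37.7 | 39.1 |
| ochre | 8.00 | 38.1 | 38.1 |
| ochre | 10.0 | 38.3 | 38.3 |
| ochre | 12.0 | 37.4 | 38.6 |
| ochre | 15.0 | 38.5 | 38.4 |
| ochre | 20.0 | 37.7 | 37.7 |
| blue | 1.00 | 30.1 | 30.1 |
| blue | 3.00 | 30.4 | 30.7 |
| blue | 5.00 | 31.2 | 30.5 |
| blue | 8.00 | 31.1 | 31.4 |
| blue | 10.0 | 30.6 | 30.4 |
| blue | 15.0 | 31.2 | 31.2 |
| blue | 20.0 | 31.6 | 31.0 |

(standard deviation of a reading: 0.5 percentage points)

- ratio of other capture product to target at 0.40 s
- ratio of other capture product to target at 25 s
- ratio of other capture product to target at 30 min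

- the analysis behind the earlier runs scatters by 0.5 percentage points, standard deviation

Both earlier runs are flat from their first samples to 20.0 min, so each run is read as its mean: in the ochre run, other capture product 37.9 % and target 38.2 %; in the blue run, 30.9 % and 30.8 %.

This reckoning assumes that both products come from one short-lived precursor, each by a step first order in its nucleophile. Their rates then stand as s times the ratio of nucleophile concentrations. Integrating gives g = f^s, where f and g are the fractions of first and second nucleophile left. Here s is the selectivity factor, the rate constant of capture by second nucleophile over that by first. The ochre run reads 1.17, the blue run 1.18, and their mean is s = 1.17.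

Time comes first among the settings. With f and g near one, the earliest ratio is s times the charge ratio, 1.03, and this is the estimate for 0.40 s. Protic impurity comes next: interpolated linearly between the runs, target in the new flask is estimated at 35.7 %. That estimate gives f = 70.2 % and g = 66.1 %, so the estimated ratio at 30 min is 0.997, with the estimate at 25 s between these two. In this reckoning, with s and the charge of first nucleophile held, the earliest ratio is proportional to the charge of second nucleophile.

The forecast gives 1, 1 and 1, holding that impurity “changes the plateau yield” but not the ratio, and it stands below this reckoning at the early time.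

The flask gives 1.03, 1.00 and 0.997.

    starting material → open intermediate (k = 0.0540 s⁻¹)
    first nucleophile + open intermediate → target (k = 29000 M⁻¹ s⁻¹)
    second nucleophile + open intermediate → other capture product (k = 34000 M⁻¹ s⁻¹)
    open intermediate → solvolysis product (k = 25.0 s⁻¹)
    open intermediate + capture agent → trapped intermediate (k = 340 M⁻¹ s⁻¹)
    starting material + protic impurity → quenched substrate (k = 36.0 M⁻¹ s⁻¹)

At the charges, second nucleophile captures open intermediate at 71.4 s⁻¹, faster than first nucleophile at 69.6 s⁻¹, and both exceed solvolysis at 25 s⁻¹. At 30 min in the flask, first nucleophile stands at 70 % of its charge and second nucleophile at 66 %, where s puts it at 65.9 %. With 1.80 equiv of second nucleophile, s puts the earliest ratio at 1.76, and that neighbouring flask gives 1.76 at 0.40 s.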